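**Assumption:** "4α" is read as 3,4-trans, i.e. upper unit (2R,3S,4S) and lower unit (2R,3S) = (+)-catechin, as the SMILES encodes. Step 6 is written for the enantiomer of TRIP that delivers (4S)-9, to be identified from the C4 epimer that the first run gives.

## Retrosynthetic overview

1. Target ⇐ global O-debenzylation of 10; the upper C2–H and C3–OH ⇐ anti-selective hydroboration–oxidation of the (4S)-4-aryl-4H-flav-2-ene 9, so C4 controls C2 and C3.
2. 9 ⇐ face-selective hydride delivery to a flat, aromatic 4-aryl-flavylium cation held as a chiral phosphate ion pair; this dearomatizes the pyrylium ring and creates C4.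
3. Flavylium ⇐ pseudobase 8 ⇐ C4–C8 bond by addition of 8-lithio-penta-O-benzylcatechin to the carbonyl of flavone 7.
4. Flavone 7 ⇐ resacetophenone + 3,4-bis(benzyloxy)benzaldehyde; the aryl-lithium ⇐ (+)-catechin by benzylation and C8 bromination.
5. Ring order: the lower A/B/C rings come intact from (+)-catechin; the upper A and B rings come from the two benzenoid starting materials; the upper C-ring is closed as a pyranone, aromatized to the pyrylium, then dearomatized.

## Route

**Step 1**
Reactants: 1, (+)-catechin
Product: 2, 3,5,7,3',4'-penta-O-benzyl-(+)-catechin, (2R,3S)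
Conditions: BnBr (7 equiv), K2CO3, DMF, rt; then NaH (1.5 equiv), 0 °C → rt, one pot
Reagents that add atoms: benzyl bromide, BrCc1ccccc1
Why: Williamson etherification of the four phenols under mild carbonate conditions and then of the C3 alkoxide with NaH; C2 and C3 are untouched.

**Step 2**
Reactants: 2, penta-O-benzyl-(+)-catechin
Product: 3, 8-bromo-3,5,7,3',4'-penta-O-benzyl-(+)-catechin, (2R,3S)
Conditions: NBS (1.0 equiv), CH2Cl2, −78 → 0 °C
Reagents that add atoms: N-bromosuccinimide, O=C1CCC(=O)N1Br
Why: Electrophilic aromatic bromination of the phloroglucinol-type A-ring, which goes to C8 because C6 is flanked by two freely rotating benzyloxy groups.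

**Step 3**
Reactants: 4, 2',4'-dihydroxyacetophenone (resacetophenone)
Product: 5, 4'-benzyloxy-2'-hydroxyacetophenone
Conditions: BnBr (1.05 equiv), K2CO3, acetone, reflux
Reagents that add atoms: benzyl bromide, BrCc1ccccc1
Why: Chemoselective Williamson etherification of the 4-OH, since the 2-OH is hydrogen-bonded to the ketone and stays free for the later ring closure.

**Step 4**
Reactants: 5, 4'-benzyloxy-2'-hydroxyacetophenone; 6, 3,4-bis(benzyloxy)benzaldehyde
Product: 7, 7-(benzyloxy)-2-[3,4-bis(benzyloxy)phenyl]-4H-chromen-4-one (tri-O-benzyl-7,3',4'-trihydroxyflavone)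
Conditions: pyrrolidine (0.5 equiv), I2 (10 mol %), DMSO, 140 °C
Reagents that add atoms: none
Why: One-pot Claisen–Schmidt aldol condensation, oxa-Michael ring closure and iodine/DMSO dehydrogenation gives the aromatic flavone directly; no stereocentre is formed.

**Step 5**
Reactants: 3, 8-bromo-penta-O-benzylcatechin (1.3 equiv); 7, tri-O-benzylflavone
Product: 8, 7-(benzyloxy)-2-[3,4-bis(benzyloxy)phenyl]-4-[(2R,3S)-penta-O-benzylcatechin-8-yl]-4H-chromen-4-ol (flavylium pseudobase; C4 carbinol epimers, irrelevant)
Conditions: t-BuLi (2.6 equiv), THF, −78 °C; then 7, −78 → 0 °C; pH 7 buffer quench; short basic-alumina plug, used crude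
Reagents that add atoms: none (t-BuLi only exchanges Br for Li; H from the quench)
Why: Halogen–lithium exchange followed by 1,2-addition of the 2,6-dialkoxyaryl-lithium to the γ-pyranone carbonyl, the same reaction type by which hindered aryl-lithiums add to xanthones and flavones to give xanthylium/flavylium precursors; the C4 carbinol centre is erased in step 6.

**Step 6 (key step)**
Reactants: 8, pseudobase
Product: 9, (4S)-7-(benzyloxy)-2-[3,4-bis(benzyloxy)phenyl]-4-[(2R,3S)-penta-O-benzylcatechin-8-yl]-4H-chromene (4-aryl-4H-flav-2-ene)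
Conditions: TRIP (10 mol %, enantiomer chosen for the 4S configuration), Hantzsch ester (diethyl 2,6-dimethyl-1,4-dihydropyridine-3,5-dicarboxylate, 1.2 equiv), 4 Å MS, toluene, −20 °C → rt, Ar, dark; filtered through basic alumina and used directly
Reagents that add atoms: none (the Hantzsch ester delivers only H)
Why: Proposed new method: the chiral phosphoric acid ionizes the 4-ol to the flat, aromatic 2,4-diaryl-1-benzopyrylium (flavylium) cation as a contact ion pair with the chiral phosphate, which also hydrogen-bonds the Hantzsch ester N–H and so delivers hydride to one face of C4, dearomatizing the pyrylium ring and setting C4 as S (asymmetric ion-pair transfer hydrogenation); the closest known reaction type is the chiral-phosphoric-acid-catalysed enantioselective 1,4-reduction of 2,4-diaryl-1-benzopyrylium ions generated in situ from chromenols with Hantzsch esters, extended here to a di-ortho-substituted 4-aryl group; any hydride attack at C2 from the same face gives the (2S)-2H-flav-3-ene, which converges to the same product in step 7.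

**Step 7**
Reactants: 9, (4S)-4-aryl-4H-flav-2-ene
Product: 10, octa-O-benzyl-fisetinidol-(4α→8)-catechin with free upper 3-OH, upper unit (2R,3S,4S), lower unit (2R,3S)
Conditions: BH3·SMe2 (5 equiv), THF, 0 °C → rt; then 3 M NaOH, 30 % H2O2, 0 °C → rt; chromatography removes the minor C4-derived diastereomer
Reagents that add atoms: hydrogen peroxide, OO (supplies the C3 oxygen; borane adds only H)
Why: Brown hydroboration–oxidation of the enol ether places boron at C3 (β to oxygen) and adds syn from the face opposite the bulky pseudo-axial C4 aryl, so C3–OH is trans to the C4 aryl and the C2 aryl is trans to C3–OH (2,3-trans-3,4-trans), with retention in the oxidation.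

**Step 8**
Reactants: 10, octabenzyl ether
Product: 11, fisetinidol-(4α,8)-catechin (target)
Conditions: H2 (1 atm), 20 % Pd(OH)2/C, THF–MeOH–H2O, rt; filter under Ar, Sephadex LH-20, lyophilize
Reagents that add atoms: none
Why: Pd-catalysed hydrogenolysis removes all eight benzyl ethers under neutral conditions that leave the interflavan C4–C8 bond, the benzylic C2–O bonds and all five stereocentres intact.

## Compound list

1 | (+)-catechin, (2R,3S) | Oc1cc(O)c2c(c1)O[C@H](c1ccc(O)c(O)c1)[C@@H](O)C2 | starting material
2 | 3,5,7,3',4'-penta-O-benzyl-(+)-catechin | C(c1ccccc1)Oc1cc(OCc2ccccc2)c2c(c1)O[C@H](c1ccc(OCc3ccccc3)c(OCc3ccccc3)c1)[C@@H](OCc1ccccc1)C2 | intermediate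
3 | 8-bromo-3,5,7,3',4'-penta-O-benzyl-(+)-catechin | C(c1ccccc1)Oc1cc(OCc2ccccc2)c2c(c1Br)O[C@H](c1ccc(OCc3ccccc3)c(OCc3ccccc3)c1)[C@@H](OCc1ccccc1)C2 | intermediate
4 | 2',4'-dihydroxyacetophenone (resacetophenone) | CC(=O)c1ccc(O)cc1O | starting material
5 | 4'-benzyloxy-2'-hydroxyacetophenone | CC(=O)c1ccc(OCc2ccccc2)cc1O | intermediate
6 | 3,4-bis(benzyloxy)benzaldehyde | O=Cc1ccc(OCc2ccccc2)c(OCc2ccccc2)c1 | starting material
7 | 7-(benzyloxy)-2-[3,4-bis(benzyloxy)phenyl]-4H-chromen-4-one | O=c1cc(-c2ccc(OCc3ccccc3)c(OCc3ccccc3)c2)oc2cc(OCc3ccccc3)ccc12 | intermediate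
8 | 7-(benzyloxy)-2-[3,4-bis(benzyloxy)phenyl]-4-(penta-O-benzylcatechin-8-yl)-4H-chromen-4-ol (C4 epimers) | C(c1ccccc1)Oc1ccc2c(c1)OC(c1ccc(OCc3ccccc3)c(OCc3ccccc3)c1)=CC2(O)c1c(OCc2ccccc2)cc(OCc2ccccc2)c2c1O[C@H](c1ccc(OCc3ccccc3)c(OCc3ccccc3)c1)[C@@H](OCc1ccccc1)C2 | intermediate
9 | (4S)-7-(benzyloxy)-2-[3,4-bis(benzyloxy)phenyl]-4-(penta-O-benzylcatechin-8-yl)-4H-chromene | C(c1ccccc1)Oc1ccc2c(c1)OC(c1ccc(OCc3ccccc3)c(OCc3ccccc3)c1)=C[C@@H]2c1c(OCc2ccccc2)cc(OCc2ccccc2)c2c1O[C@H](c1ccc(OCc3ccccc3)c(OCc3ccccc3)c1)[C@@H](OCc1ccccc1)C2 | intermediate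
10 | octa-O-benzyl-fisetinidol-(4α→8)-catechin, upper 3-OH free, (2R,3S,4S)/(2R,3S) | C(c1ccccc1)Oc1ccc2c(c1)O[C@H](c1ccc(OCc3ccccc3)c(OCc3ccccc3)c1)[C@@H](O)[C@@H]2c1c(OCc2ccccc2)cc(OCc2ccccc2)c2c1O[C@H](c1ccc(OCc3ccccc3)c(OCc3ccccc3)c1)[C@@H](OCc1ccccc1)C2 | intermediate
11 | fisetinidol-(4α,8)-catechin | Oc1ccc2c(c1)O[C@H](c1ccc(O)c(O)c1)[C@@H](O)[C@@H]2c1c(O)cc(O)c2c1O[C@H](c1ccc(O)c(O)c1)[C@@H](O)C2 | target

## Summary

Total steps: 8. Longest linear sequence: 6 (steps 1, 2, 5, 6, 7, 8, or 3, 4, 5, 6, 7, 8).

Three steps most likely to fail: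

1. **Step 6** (face selectivity with a bulky chiral 4-aryl group; possible over-reduction of the enol ether). Fallback: set the stereochemistry on a simple chromone instead. Asymmetric Pd(II)/PyOx or Rh/diphosphine conjugate addition of 3,4-bis(benzyloxy)phenylboronic acid to 7-benzyloxychromone gives the (S)-flavanone; enol triflate formation and Negishi coupling with the arylzinc from 3 give the (2S)-4-aryl-2H-flav-3-ene. Hydroboration anti to the C2 aryl then gives the same 10.

2. **Step 5** (hindered aryl-lithium adding to a deactivated pyranone carbonyl; labile pseudobase). Fallback: drop the organolithium. Activate flavone 7 with Tf2O or POCl3 to the 4-triflyloxy/4-chloro-flavylium salt and let unbrominated 2 attack through C8 by electrophilic aromatic substitution. Aqueous NaHCO3 converts the resulting 4-aryl-flavylium salt to 8 for step 6.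

3. **Step 7** (β-aryloxy-borane elimination with ring opening; incomplete facial control). Fallback: replace hydroboration with DMDO epoxidation of the enol ether anti to the C4 aryl, then Et3SiH/BF3·OEt2 reductive opening at the acetal carbon C2. Axial hydride delivery to the oxocarbenium gives the all-equatorial 2,3-trans-3,4-trans flavan-3-ol.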